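I decided to count enzyme by what the impurity leaves of it, and to run each flask forward on that count.

| flask | starting material | free enzyme | impurity | temperature | remark | time |
|---|---|---|---|---|---|---|
| Tuesday's | 0.15 M | 11 µM | 1.9 µM | 10 °C | run made earlier |  |
| Saturday's | 0.15 M | 29 µM | 1.9 µM | 21 °C | run made earlier |  |
| Sunday's | 0.15 M | 47 µM | 1.9 µM | 10 °C | run made earlier |  |
| Monday's | 0.15 M | 15 µM | 5.1 µM | 21 °C | run made earlier |  |
| elm | 0.15 M | 50 µM | 8.0 µM | 5 °C |  | 1.0 h |
| oak | 0.15 M | 15 µM | 1.9 µM | 25 °C |  | 1.0 h |

| run | time / min | product / % |
|---|---|---|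
| Tuesday's | 30.0 | 5 |
| Tuesday's | 60.0 | 9 |
| Tuesday's | 120 | 15 |
| Saturday's | 5.00 | 7 |
| Saturday's | 12.0 | 11 |
| Saturday's | 25.0 | 20 |
| Saturday's | 60.0 | 29 |
| Sunday's | 10.0 | 11 |
| Sunday's | 25.0 | 15 |
| Sunday's | 50.0 | 30 |
| Sunday's | 120 | 41 |
| Monday's | 5.00 | 0 |
| Monday's | 12.0 | 4 |
| Monday's | 25.0 | 10 |
| Monday's | 60.0 | 10 |

(scatter of a reading: 2 percentage points)

- the winner by amount of product, in percent of the starting material charged; "neither" if no more than 2 percentage points parts them (elm / oak / neither)
- how much product is there at the end, in percent of the starting material charged: elm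
- how much product is there at the end, in percent of the starting material charged: oak

- a reading or a percentage of product counts all its forms, free or not

For the first instants I took it that the impurity, charged in the smaller amount and so the limiting reagent, spends free enzyme one for one. That balance gives working enzyme, the charge of free enzyme minus the charge of impurity: 42.0 µM in elm and 13.1 µM in oak. I tested it on the two runs at 21 °C. Saturday's last reading over Monday's is 2.90, a ratio with much scatter, since each reading carries 2 percentage points. Working enzyme predicts 2.74, and the bare charges predict 1.93.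

Through the middle of a run I let product grow with working enzyme. The end needed more thought. Monday's run read 10 % at both 25.0 min and 60.0 min, while Saturday's climbed to 29 %, so I did not take product at that level to be what stopped Monday's run. I read a race instead: some loss of starting material that needs no enzyme ends a warm flask, and the product reached scales with working enzyme.

Oak is warmer than Monday's run, and scaling Monday's last reading by working enzyme gave me 13.2 %. Elm is cold, and I expected it to be still running at its end, so I scaled Sunday's reading of 30 % at 50.0 min by working enzyme and took a rough factor 0.7 for the colder bath, which gave 19.6 %. So I expected elm ahead.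

The forecast said neither, with elm at 20 % (14 % to 26 %) and oak at 22 % (15 % to 29 %), on the reading “product inhibition, with the impurity removing about its own amount of enzyme”; mine parted from it on the winner. The simulation gave 14.9 % in oak and 23.6 % in elm, so elm came out ahead.

    free enzyme → unfolded enzyme (k = 1.40 × 10⁻⁶ s⁻¹, Ea = 288 kJ mol⁻¹)
    starting material + free enzyme → product + free enzyme, rate k2*[starting material]*[free enzyme]/(1 + ([starting material]/Km2) + ([product]/Kp2)) (0.740 M, 0.140 M, k = 14.0 M⁻¹ s⁻¹, Ea = 55.0 kJ mol⁻¹)
    free enzyme + impurity → spent catalyst (k = 5000 M⁻¹ s⁻¹, Ea = 23.0 kJ mol⁻¹)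
    starting material ⇌ dormant form (K = 8.70, k = 0.00110 s⁻¹, Ea = 77.0 kJ mol⁻¹, ΔH = 3.00 kJ mol⁻¹)
    crystals ⇌ product, rate k5*(cs5 - [product]) while solid is left; crystals form when [product] > cs5 (solubility = 0.0560 M, k = 0.0260 s⁻¹)
    (constants at 25 °C)

At 1.00 h elm held free enzyme at 84.0 % of its charge, spent catalyst at 16.0 % and unfolded enzyme at 0 %, and working enzyme is 84.0 % of that charge. The forward half-life of starting material towards dormant form, that step's forward rate alone, was 0.18 h in oak against 1.6 h in elm, and at 1.00 h dormant form stood at 76.5 % in oak against 28.9 % in elm. For the neighbour with 200 µM of free enzyme and elm's impurity, the balance gives 192 µM of working enzyme, 96.0 % of its charge. At 1.00 h the simulation showed free enzyme in that neighbour at 96.0 % and product at 64.2 %, crystals counted in.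

The runs were generated by integration from invented constants; the scatter is artificial.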